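**Retrosynthetic overview**
- Feature: in ring A the run C3(Br)–C4(Cl)–C5(Br)–C6(H) has the substitution pattern of C3–C6 of a 2-pyrone. The adjacent pair C1(OH)/C2(OAr) is a two-carbon unit with two unlike oxygen functions, which can be stored as an alkyne.
- C1–OH is traced back to C1–B (boronate oxidation), so the two catechol oxygens are never equivalent.
- Ring A is the only ring formed, since ring B is bought as 2,4-dibromophenol. It is cut at C2–C3 and C1–C6: Diels–Alder addition of the pinacol boronate of 2,4-dibromophenoxyacetylene to 3,5-dibromo-4-chloro-2-pyrone, then loss of CO2.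
- Alkyne arm: phenol → 2-bromoethyl ether → vinyl ether → bromovinyl ether → ethynyl ether → alkynyl boronate, using only bases that spare the aryl bromides.
- Pyrone arm: 4-hydroxy-2-pyrone → 3,5-dibromide (enol-directed) → 4-chloride (POCl3).

Key step: step 8

Remark: ring A is numbered C1(OH), C2(OAr), C3(Br), C4(Cl), C5(Br), C6(H). The target is achiral, so the alkene geometry of 6 and the racemic centres of 5 and 18 are transient.

**Step 1**
Reactants: 1 2,4-dibromophenol; 2 1,2-dibromoethane
Product: 3 2,4-dibromo-1-(2-bromoethoxy)benzene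
Conditions: K2CO3 (2 equiv), 2 (5 equiv), MeCN, reflux
Reagents that add atoms: 1,2-dibromoethane (2), BrCCBr
Why: Williamson ether synthesis; K2CO3 fully ionises the acidic phenol, and the large excess of dihalide limits SN2 attack to one end and suppresses the bis(aryloxy)ethane.

**Step 2**
Reactants: 3 2,4-dibromo-1-(2-bromoethoxy)benzene
Product: 4 2,4-dibromo-1-(ethenyloxy)benzene
Conditions: KOtBu (1.5 equiv), THF, 0 °C → rt
Reagents that add atoms: none
Why: E2 dehydrobromination by a hindered alkoxide, the standard route from 2-haloethyl aryl ethers to aryl vinyl ethers; the aryl bromides are inert to KOtBu in THF at this temperature.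

**Step 3**
Reactants: 4 2,4-dibromo-1-(ethenyloxy)benzene
Product: 6 (Z)-2,4-dibromo-1-[(2-bromoethenyl)oxy]benzene, via 1,2-dibromoethyl ether 5 (not isolated)
Conditions: Br2 (1.0 equiv), CH2Cl2, −78 °C; then iPr2NEt (2 equiv), −78 → 40 °C
Reagents that add atoms: bromine, BrBr
Why: Electrophilic bromine addition to the enol ether C=C, which is far more nucleophilic than the twice-brominated ring B, then amine-induced dehydrobromination with loss of the labile alpha-bromo ether bromide; the Z isomer should predominate as in the alkyl series, and every bromovinyl isomer converges on the same alkyne in step 4.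

**Step 4**
Reactants: 6 (Z)-2,4-dibromo-1-[(2-bromoethenyl)oxy]benzene
Product: 8 2,4-dibromo-1-(ethynyloxy)benzene, via potassium acetylide 7 (not isolated)
Conditions: KOtBu (2.2 equiv), THF, −78 → 0 °C; sat. aq NH4Cl, −78 °C; kept cold and used promptly
Reagents that add atoms: none
Why: Anti-E2 dehydrobromination of a vinyl bromide (in the Z isomer the H on the oxygen-bearing carbon is trans to Br), the classical entry to aryloxyacetylenes; the second equivalent of base holds the product as acetylide 7, which shields it from alkoxide addition until the cold quench.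

**Step 5**
Reactants: 8 2,4-dibromo-1-(ethynyloxy)benzene; 9 2-isopropoxy-4,4,5,5-tetramethyl-1,3,2-dioxaborolane
Product: 12 2-[(2,4-dibromophenoxy)ethynyl]-4,4,5,5-tetramethyl-1,3,2-dioxaborolane, via alkynylmagnesium bromide 10 (not isolated), via isopropoxyborate ate complex 11 (not isolated)
Conditions: EtMgBr (1.0 equiv), THF, 0 °C; 9 (1.05 equiv), −78 → −20 °C; HCl (1.0 equiv, 2 M in Et2O), −78 °C → rt; filtration under Ar, no water, no silica
Reagents that add atoms: 2-isopropoxy-4,4,5,5-tetramethyl-1,3,2-dioxaborolane (9), CC(C)OB1OC(C)(C)C(C)(C)O1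
Why: Alkyne metalation, borylation with an alkoxy pinacol borate and anhydrous acid release of the ate complex (the standard alkynyl boronate synthesis); proton transfer to EtMgBr is much faster than Br/Mg exchange at the aryl bromides, which is why no alkyllithium is used.

**Step 6**
Reactants: 13 4-hydroxy-2H-pyran-2-one
Product: 15 3,5-dibromo-4-hydroxy-2H-pyran-2-one, via 3-bromo-4-hydroxy-2-pyrone 14 (not isolated)
Conditions: Br2 (2.2 equiv), AcOH, rt → 50 °C
Reagents that add atoms: bromine, BrBr
Why: Twofold electrophilic halogenation of a vinylogous acid; C3, between the enol and the lactone carbonyl, reacts first, and C5, the beta-carbon of the ring enol ether next to the 4-OH, reacts second, while HBr in AcOH lets any kinetic 3,3-dibromide pass bromine on to C5.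

**Step 7**
Reactants: 15 3,5-dibromo-4-hydroxy-2H-pyran-2-one
Product: 17 3,5-dibromo-4-chloro-2H-pyran-2-one, via pyron-4-yl dichlorophosphate 16 (not isolated)
Conditions: POCl3 (5 equiv), BnEt3NCl (0.2 equiv), MeCN, 80 °C; cold, brief aqueous work-up
Reagents that add atoms: phosphoryl chloride, O=P(Cl)(Cl)Cl
Why: Deoxychlorination of a vinylogous acid by O-phosphorylation and addition–elimination of chloride at C4, the vinylogous acyl position; C3 and C5 are not acceptor positions, so the bromines should not be exchanged.

**Step 8**
Reactants: 12 2-[(2,4-dibromophenoxy)ethynyl]-4,4,5,5-tetramethyl-1,3,2-dioxaborolane; 17 3,5-dibromo-4-chloro-2H-pyran-2-one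
Product: 19 2-[3,5-dibromo-4-chloro-2-(2,4-dibromophenoxy)phenyl]-4,4,5,5-tetramethyl-1,3,2-dioxaborolane, via bridged lactone cycloadduct 18 (not isolated)
Conditions: 12 (1.5 equiv), BHT (5 mol %), dry o-xylene, Ar, 110 → 140 °C
Reagents that add atoms: none
Why: Proposed new method: the electron-poor diene C3=C4–C5=C6 of 17 and the oxygen-activated alkyne of 12 should combine in an inverse-electron-demand, probably asynchronous, [4+2] cycloaddition that forms C2–C3 and C1–C6 to give bridged lactone 18, which loses CO2 by retro-[4+2] at the reaction temperature and leaves ring A as a benzene ring with boron at C1. The closest known reaction type is the thermal cycloaddition of 2-pyrones with alkynyl pinacol boronates to aryl boronates, and the polarity follows the addition of enol ethers to brominated 2-pyrones; the new element is an alkyne that bears both oxygen and boron. Ring A closes intermolecularly in the suprafacial [4+2] mode, with four ring atoms from the pyrone and two from the alkyne. The two bridgehead stereocentres of 18 disappear with CO2, so no stereocontrol is required. The step needs regioselectivity: the oxygen lone pair and the vacant boron orbital polarise the triple bond in the same sense, so the boron-bearing carbon is the nucleophilic end and attacks C6, the remote acceptor terminus of the dienoate, the oxygen-bearing carbon closes on C3, and the bulky boronate also avoids the brominated C3. An aryl ynol ether has no beta-hydrogen for retro-ene collapse to a ketene, so it should tolerate the heating.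

**Step 9**
Reactants: 19 2-[3,5-dibromo-4-chloro-2-(2,4-dibromophenoxy)phenyl]-4,4,5,5-tetramethyl-1,3,2-dioxaborolane
Product: 21 3,5-dibromo-4-chloro-2-(2,4-dibromophenoxy)phenol, via aryl pinacol borate 20 (not isolated)
Conditions: 30% aq H2O2, 1 M NaOH, THF, 0 °C → rt; then 1 M HCl
Reagents that add atoms: hydrogen peroxide, OO
Why: Boronate oxidation; hydroperoxide adds to boron, the aryl group migrates from B to O at the same carbon, and borate 20 is hydrolysed, while the halogens lack the activation needed for substitution by hydroxide at this temperature.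

**Compound list**
1 | 2,4-dibromophenol | Oc1ccc(Br)cc1Br | starting material
2 | 1,2-dibromoethane | BrCCBr | starting material
3 | 2,4-dibromo-1-(2-bromoethoxy)benzene | BrCCOc1ccc(Br)cc1Br | intermediate
4 | 2,4-dibromo-1-(ethenyloxy)benzene | C=COc1ccc(Br)cc1Br | intermediate
5 | 2,4-dibromo-1-(1,2-dibromoethoxy)benzene (racemic, not isolated) | BrCC(Br)Oc1ccc(Br)cc1Br | intermediate
6 | (Z)-2,4-dibromo-1-[(2-bromoethenyl)oxy]benzene | Br/C=C\Oc1ccc(Br)cc1Br | intermediate
7 | potassium (2,4-dibromophenoxy)acetylide (not isolated) | [K+].[C-]#COc1ccc(Br)cc1Br | intermediate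
8 | 2,4-dibromo-1-(ethynyloxy)benzene | C#COc1ccc(Br)cc1Br | intermediate
9 | 2-isopropoxy-4,4,5,5-tetramethyl-1,3,2-dioxaborolane | CC(C)OB1OC(C)(C)C(C)(C)O1 | starting material
10 | [(2,4-dibromophenoxy)ethynyl]magnesium bromide (not isolated) | Br[Mg]C#COc1ccc(Br)cc1Br | intermediate
11 | bromomagnesium [(2,4-dibromophenoxy)ethynyl](isopropoxy)(pinacolato)borate (not isolated) | CC(C)O[B-]1(C#COc2ccc(Br)cc2Br)OC(C)(C)C(C)(C)O1.[Mg+]Br | intermediate
12 | 2-[(2,4-dibromophenoxy)ethynyl]-4,4,5,5-tetramethyl-1,3,2-dioxaborolane | CC1(C)OB(C#COc2ccc(Br)cc2Br)OC1(C)C | intermediate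
13 | 4-hydroxy-2H-pyran-2-one | O=c1cc(O)cco1 | starting material
14 | 3-bromo-4-hydroxy-2H-pyran-2-one (not isolated) | O=c1occc(O)c1Br | intermediate
15 | 3,5-dibromo-4-hydroxy-2H-pyran-2-one | O=c1occ(Br)c(O)c1Br | intermediate
16 | 3,5-dibromo-2-oxo-2H-pyran-4-yl dichlorophosphate (not isolated) | O=c1occ(Br)c(OP(=O)(Cl)Cl)c1Br | intermediate
17 | 3,5-dibromo-4-chloro-2H-pyran-2-one | O=c1occ(Br)c(Cl)c1Br | intermediate
18 | 4,7-dibromo-8-chloro-5-(2,4-dibromophenoxy)-6-(4,4,5,5-tetramethyl-1,3,2-dioxaborolan-2-yl)-2-oxabicyclo[2.2.2]octa-5,7-dien-3-one (racemic, one enantiomer drawn, not isolated) | O=C1O[C@@H]2C(Br)=C(Cl)[C@@]1(Br)C(Oc3ccc(Br)cc3Br)=C2B4OC(C)(C)C(C)(C)O4 | intermediate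
19 | 2-[3,5-dibromo-4-chloro-2-(2,4-dibromophenoxy)phenyl]-4,4,5,5-tetramethyl-1,3,2-dioxaborolane | CC1(C)OB(OC1(C)C)c1cc(Br)c(Cl)c(Br)c1Oc1ccc(Br)cc1Br | intermediate
20 | 2-[3,5-dibromo-4-chloro-2-(2,4-dibromophenoxy)phenoxy]-4,4,5,5-tetramethyl-1,3,2-dioxaborolane (not isolated) | CC1(C)OB(Oc2cc(Br)c(Cl)c(Br)c2Oc2ccc(Br)cc2Br)OC1(C)C | intermediate
21 | 3,5-dibromo-4-chloro-2-(2,4-dibromophenoxy)phenol | Oc1cc(Br)c(Cl)c(Br)c1Oc1ccc(Br)cc1Br | target

**Step count**
Total: 9 steps. Longest linear sequence: 7 steps (1, 2, 3, 4, 5, 8, 9).

**Steps most likely to fail**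

1. Step 8.
   - The push–pull alkyne may oligomerise or lose boron by adventitious protonolysis faster than it adds.
   - A zwitterionic pathway may collapse at C5 or displace chloride at C4.
   - Regiocontrol may erode at the temperature required.
   - The fallback uses known chemistry only and no cycloaddition. It sets out from 2,4-dibromophenol 1 and comes back at target 21. Purchased 4-chloro-2-fluorobenzaldehyde F1 is brominated twice with NBS in concentrated H2SO4, where CHO (meta), F (ortho/para) and Cl (ortho) all direct to C3 and C5, to give 3,5-dibromo-4-chloro-2-fluorobenzaldehyde F2. Phenol 1 then displaces the fluoride ortho to the formyl group (SNAr, K2CO3, DMAc, 90 °C). Fluoride should leave far faster than the doubly flanked para chloride, giving 3,5-dibromo-4-chloro-2-(2,4-dibromophenoxy)benzaldehyde F3. Baeyer–Villiger oxidation (mCPBA, CH2Cl2, reflux), with aryl migration assisted by the ortho aryloxy donor, gives 3,5-dibromo-4-chloro-2-(2,4-dibromophenoxy)phenyl formate F4. Methanolysis (K2CO3, MeOH) releases 21.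

2. Step 5.
   - The ate complex may revert to acetylide and borate on warming.
   - A slight excess of HCl may add across the ynol ether or cleave the C–B bond.
   - The product may hydrolyse during isolation.
   - The fallback sets out from 8 and comes back at 12. It is a catalytic dehydrogenative C–H borylation of the terminal alkyne with pinacolborane (Fe(OTf)2 with DABCO, or ZnBr2, toluene, 60–100 °C). This needs no organometallic base, no ate complex and no acid, and it makes no compound outside the list (F0).

3. Step 6.
   - The second bromination may occur again at C3, followed by ring opening of the resulting dione.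
   - Alternatively the reaction may stall after the first bromination.
   - The fallback sets out from 13 and comes back at 15. The enol is masked first (Me2SO4, K2CO3, acetone) as 4-methoxy-2H-pyran-2-one F5, which cannot form a 3,3-dibromo dione. NBS (2.2 equiv, MeCN, rt → 50 °C) should then place bromine at C3 and C5 to give 3,5-dibromo-4-methoxy-2H-pyran-2-one F6. BBr3 (CH2Cl2, −78 °C → rt) cleaves the methyl ether to 15.

**Further compounds**
F1 | step 8 | 4-chloro-2-fluorobenzaldehyde (purchased) | O=Cc1ccc(Cl)cc1F
F2 | step 8 | 3,5-dibromo-4-chloro-2-fluorobenzaldehyde | O=Cc1cc(Br)c(Cl)c(Br)c1F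
F3 | step 8 | 3,5-dibromo-4-chloro-2-(2,4-dibromophenoxy)benzaldehyde | O=Cc1cc(Br)c(Cl)c(Br)c1Oc1ccc(Br)cc1Br
F4 | step 8 | 3,5-dibromo-4-chloro-2-(2,4-dibromophenoxy)phenyl formate | O=COc1cc(Br)c(Cl)c(Br)c1Oc1ccc(Br)cc1Br
F0 | step 5 | none | none
F5 | step 6 | 4-methoxy-2H-pyran-2-one | COc1ccoc(=O)c1
F6 | step 6 | 3,5-dibromo-4-methoxy-2H-pyran-2-one | COc1c(Br)coc(=O)c1Br
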